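South-east, with 0.54 M of nucleophile, shows 0% electrophile at 1.04 d, while north-west, with 0.36 M, still holds 19.9% at 6.00 d. By the first north-west reading 0.184 M of electrophile has reacted, which is 1.96 nucleophile charged per electrophile reacted. The stall suggests that nucleophile is the limiting reagent and that about two go per electrophile.

common to all: electrophile 0.25 M; solid base 0.375 M
- north-west: nucleophile 0.36 M; run made earlier
- south-east: nucleophile 0.54 M; run made earlier
- elm: nucleophile 0.300 M; time 8.0 d
- maple: nucleophile 0.450 M; time 8.0 d

- north-west (time / d: electrophile / %, target / %): 0.417: 26.5, 62.4; 1.04: 25.0, 49.1; 2.08: 22.3, 31.7; 3.00: 21.3, 21.5; 4.00: 20.3, 14.8; 6.00: 19.9, 7.9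
- south-east (time / d: electrophile / %, target / %): 0.417: 0.6, 83.2; 1.04: 0, 64.1; 2.08: 0.5, 39.7; 3.00: 0, 26.5; 4.00: 0, 17.3; 6.00: 0, 6.7

(scatter of a reading: 0.5 percentage points)

- part of the electrophile that has reacted at the end, elm
- part of the electrophile that has reacted at the end, maple
- what raising the concentration of nucleophile from its lowest to its highest value here does to the part of the electrophile that has reacted (changes below 5 percentage points count as none) (it rises / no change / it falls)

- given per volume of solution although it is solid: solid base
- at the start none of the solid base is in solution

It pays to reckon the fraction left. For elm the shortfall, one minus [nucleophile]/(two [electrophile]) at the charge, is the part of the electrophile left over if each electrophile takes two of the charged nucleophile: 40.0%.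

| run | shortfall | left, first reading | left, last reading |
|---|---|---|---|
| north-west | 28.0% | 26.5% | 19.9% |
| south-east | −8.00% | 0.6% | 0% |

A shortfall below zero reads as no electrophile left, and south-east agrees within the scatter. In north-west the shortfall lies near the first reading, but the electrophile then creeps down, so one number is not enough. The readings run on to 20.3% at 4.00 d and 19.9% at 6.00 d, where the reading of electrophile left is 0.711 of the shortfall.

Keeping that share, which rests on one reading of one run, the reckoning here gives 71.6% reacted for elm. For maple, with shortfall 10.0%, it gives 92.9% reacted, a rise of 21 percentage points.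

The forecast gives 67% for elm and 99% for maple, and the trend: it rises. Its ground is that “the nucleophile is limiting”. The reckoning here puts elm higher and maple lower.

The flask gives 71.5% for elm and 96.0% for maple: it rises, by 24 points.

    acid set free + free base ⇌ salt of the base (K = 4.10 M⁻¹, k = 0.112 M⁻¹ min⁻¹)
    2 free base → self-condensation product (k = 0.00318 M⁻¹ min⁻¹)
    nucleophile + acid set free ⇌ protonated nucleophile, settled at all times (K = 13000 M⁻¹)
    electrophile + nucleophile → acid set free + target (k = 0.0789 M⁻¹ min⁻¹)
    solid base ⇌ free base, rate k5*(cs5 - [free base]) while solid is left; crystals form when [free base] > cs5 (solubility = 49.0 mM, k = 0.0188 min⁻¹)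
    target → over-reaction product (k = 3.15 × 10⁻⁴ min⁻¹)

At 8.00 d elm holds 0.064% of its nucleophile, and its electrophile left, 28%, is 0.711 of the shortfall. Maple's 4.0% is 0.405 of its shortfall, a smaller share than north-west's. The neighbour is elm with 0.42 M of electrophile. Its shortfall is 64.3%, and the share 0.711 turns that into 45.7% left. The neighbour leaves 53% at 8.00 d, so 47.1% has reacted.

(All runs are calculated with constants of no real substance; the scatter is artificial.)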